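**Plan**

1. Locants (tricyclo[5.4.0.0^{2,8}]undecane): C1, C7, C8 = cyclobutane CH; C2 = cyclobutane C–CH3; C3, C5 = CH–O; C4 = CH2; C6 = C(CH3)(CH2OH); C9 = CH–CH3; C10 = CH2; C11 = C=O.
2. Retrosynthetic cuts, in order: both ester C–O bonds; C9–CH3 (cuprate on a C9=C10–C11=O enone made by allylic oxidation of a C9=C10 alkene); C6–C7; C7–C1 (cyclobutane bond α to the C5 ketone, enolate alkylation of a cis-decalone tosylate); back to (R)-Wieland–Miescher ketone.
3. Enabling feature: in the seven-membered ring C2–C3–C4–C5–C6–C7–C8 the quaternary C6 (CH3, CH2OH) sits between the oxygenated C5 and the cyclobutane CH C7. This is the α-quaternary β-hydroxy ketone pattern left by a semipinacol 1,2-shift of a tertiary epoxy alcohol, so C6 is inserted between C5 and C7 of a six-membered ketone ring (six → seven).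
4. Forward order of rings: decalin → cyclobutane (tricyclo[4.4.0.0^{2,7}]decane core) → enlargement to the seven-membered ring → functionalisation of the remaining six-membered ring → esters.
5. Stereochemistry: C2 from (R)-Wieland–Miescher ketone (fixes C1, C7, C8 through the cage); C3 by ligand-controlled conjugate borylation; C6 by hydroxyl-directed epoxidation and the stereospecific shift; C5 by hydride delivery from the C6 CH2OH; C9 by cuprate addition anti to the C2 methyl.

Key step: step 12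

Remark: intermediates 7–15 carry tricyclo[4.4.0.0^{2,7}]decane locants (C1 = C–CH3; C2, C6, C7 = cyclobutane CH; C8 = C=O). "Syn to C6" in that series and "syn to C1" in the undecane series name the same ring face. Enantiopure (R)-Wieland–Miescher ketone is taken as purchased.

**Step 1**
Reactants: 1 (R)-Wieland–Miescher ketone
Product: 2 (4aR,5R)-5-hydroxy-4a-methyl-4,4a,5,6,7,8-hexahydronaphthalen-2(3H)-one
Conditions: NaBH4 (0.3 equiv), EtOH, 0 °C
Reagents that add atoms: none
Why: Chemoselective borohydride reduction of the saturated ketone beside the enone; hydride should enter anti to the axial angular methyl, giving the carbinol cis to CH3, the established course for this diketone.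

**Step 2**
Reactants: 2 hydroxy enone
Product: 3 (1R,8aR)-8a-methyl-6-oxo-1,2,3,4,6,7,8,8a-octahydronaphthalen-1-yl 4-methylbenzenesulfonate
Conditions: TsCl, pyridine, DMAP (cat.), 0 °C → rt
Reagents that add atoms: p-toluenesulfonyl chloride, Cc1ccc(cc1)S(=O)(=O)Cl
Why: O-Sulfonylation of the secondary alcohol with retention, installing the leaving group cis to the angular methyl.

**Step 3**
Reactants: 3 enone tosylate
Product: 5 4-hydroxy-8a-methyl-6-oxo-1,2,3,4,6,7,8,8a-octahydronaphthalen-1-yl 4-methylbenzenesulfonate (1-OTs 4-OH 8a-CH3 all cis), via dienol silyl ether 4 (not isolated)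
Conditions: TMSOTf, Et3N, CH2Cl2, 0 °C; then m-CPBA, CH2Cl2, −15 °C; dilute HCl work-up
Reagents that add atoms: m-chloroperbenzoic acid, OOC(=O)c1cccc(Cl)c1; trimethylsilyl triflate, C[Si](C)(C)OS(=O)(=O)C(F)(F)F (silicon only in 4)
Why: Vinylogous Rubottom oxidation: soft enolisation gives the linear dienol silyl ether, and the peracid should attack its γ-carbon axially on the face syn to the angular methyl, as in the 6β-hydroxylation of steroidal 3,5-dienol ethers.

**Step 4**
Reactants: 5 γ-hydroxy enone tosylate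
Product: 6 4-hydroxy-8a-methyl-6-oxodecahydronaphthalen-1-yl 4-methylbenzenesulfonate (cis-fused; 1-OTs, 4-OH, 4a-H and 8a-CH3 on one face)
Conditions: [Ir(cod)(PCy3)(py)]PF6 (5 mol%), H2 (1 atm), CH2Cl2, rt
Reagents that add atoms: none
Why: Hydroxyl-directed hydrogenation with Crabtree's catalyst: iridium bound to the allylic 4-OH should deliver H2 to the same face of the enone double bond, so the new ring-fusion hydrogen is cis to 4-OH and to the angular methyl (cis-decalin).

**Step 5**
Reactants: 6 cis-decalone tosylate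
Product: 7 3-hydroxy-1-methyltricyclo[4.4.0.0^{2,7}]decan-8-one (3-OH on the side of C1)
Conditions: NaH, DMSO (NaCH2S(O)CH3, 3 equiv), rt
Reagents that add atoms: none
Why: Intramolecular enolate C-alkylation (4-exo-tet, SN2 with inversion at the sulfonate carbon): in the cis-decalin the C5 enolate carbon lies behind the C1–OTs bond, a known closure mode of such keto sulfonates, the other enolate cannot reach the σ* orbital, and the new ring-fusion centres are fixed by the cage.

**Step 6**
Reactants: 7 tricyclic hydroxy ketone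
Product: 8 1-methyltricyclo[4.4.0.0^{2,7}]dec-3-en-8-one
Conditions: Burgess reagent, toluene, 60 °C
Reagents that add atoms: none
Why: Burgess syn-elimination of the secondary alcohol, which can only run toward the CH2 because the other β-hydrogen is at a bridgehead (anti-Bredt alkene).

**Step 7**
Reactants: 8 ene ketone
Product: 9 1-methyltricyclo[4.4.0.0^{2,7}]deca-3,9-dien-8-one
Conditions: IBX, DMSO/toluene, 75 °C
Reagents that add atoms: none
Why: IBX α,β-dehydrogenation of the ketone through its enol, which can form only toward the CH2 since the other α-carbon is the cyclobutane bridgehead.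

**Step 8**
Reactants: 9 dienone
Product: 11 10-hydroxy-1-methyltricyclo[4.4.0.0^{2,7}]dec-3-en-8-one (10-OH syn to C6), via β-boryl ketone 10 (not isolated)
Conditions: CuCl (5 mol%), NaOt-Bu (10 mol%), Josiphos-type bisphosphine (6 mol%, antipode selected for delivery to the face syn to C6), B2pin2, MeOH, THF, rt; then NaBO3·4H2O, THF/H2O
Reagents that add atoms: bis(pinacolato)diboron, CC1(C)OB(OC1(C)C)B1OC(C)(C)C(C)(C)O1 (boron only in 10); sodium perborate, [Na+].[Na+].O[B-]1(O)OO[B-](O)(O)OO1 (oxygen of 11)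
Why: Copper-catalysed asymmetric conjugate borylation then C–B oxidation with retention; the enone bridge lies in a local pseudo-mirror plane flanked by two cyclobutane C–H bonds, so substrate bias should be small and the chiral ligand should decide the face.

**Step 9**
Reactants: 11 β-hydroxy ketone
Product: 12 10-(tert-butyldimethylsilyloxy)-1-methyltricyclo[4.4.0.0^{2,7}]dec-3-en-8-one
Conditions: TBSOTf, 2,6-lutidine, CH2Cl2, −78 → 0 °C
Reagents that add atoms: tert-butyldimethylsilyl triflate, CC(C)(C)[Si](C)(C)OS(=O)(=O)C(F)(F)F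
Why: O-Silylation of the hindered secondary alcohol, which protects it and places a bulky group on the face syn to C6.

**Step 10**
Reactants: 12 silyloxy ketone; 13 isopropenylmagnesium bromide
Product: 14 10-(tert-butyldimethylsilyloxy)-1-methyl-8-(prop-1-en-2-yl)tricyclo[4.4.0.0^{2,7}]dec-3-en-8-ol (8-OH and 10-OSi syn to C6; isopropenyl syn to C2)
Conditions: LaCl3·2LiCl, THF, 0 °C
Reagents that add atoms: none
Why: Lanthanide-promoted Grignard 1,2-addition (enolisation and β-elimination suppressed); the nucleophile should enter anti to the 1,3-related silyloxy group, giving the carbinol with OH cis to OSi.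

**Step 11**
Reactants: 14 tertiary allylic alcohol
Product: 15 10-(tert-butyldimethylsilyloxy)-1-methyl-8-[(R)-2-methyloxiran-2-yl]tricyclo[4.4.0.0^{2,7}]dec-3-en-8-ol
Conditions: VO(acac)2 (5 mol%), t-BuOOH, CH2Cl2, 0 °C → rt
Reagents that add atoms: tert-butyl hydroperoxide, CC(C)(C)OO
Why: Vanadium-catalysed hydroxyl-directed epoxidation, chemoselective for the allylic-alcohol alkene over the remote ring alkene; in the vanadate transition state the smaller ring CH2 should eclipse the vinylic methyl (A(1,2) strain) while the cyclobutane CH points away, which defines the face shown.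

**Step 12**
Reactants: 15 tertiary epoxy alcohol
Product: 16 3-(tert-butyldimethylsilyloxy)-6-(hydroxymethyl)-2,6-dimethyltricyclo[5.4.0.0^{2,8}]undec-9-en-5-one (3-OSi and 6-CH2OH syn to C1; 6-CH3 syn to C8)
Conditions: ZnBr2 (1.5 equiv), CH2Cl2, 0 °C → rt
Reagents that add atoms: none
Why: Zn(II) binds the tertiary hydroxyl and the epoxide oxygen; as the tertiary C–O bond of the epoxide ionises, the ring bond from the carbinol carbon to the cyclobutane CH (future C5–C7) shifts to the epoxide carbon, the carbinol becomes the C5 ketone and the epoxide oxygen ends as the primary alkoxide, so the epoxide carbon enters the ring as C6. The closest known reaction type is the Lewis-acid semipinacol rearrangement of tertiary α-hydroxy epoxides with ring enlargement of cycloalkanols to α-quaternary β-hydroxy cycloalkanones. No ring is closed by cyclisation: the seven-membered ring arises from the six-membered one by a suprafacial 1,2-alkyl shift, and the cyclobutane and cyclohexene rings are untouched. The only new stereocentre, C6, is set stereospecifically by the epoxide configuration (the migrating carbon attacks anti to the breaking C–O bond and keeps its own configuration). The step needs migration of the cyclobutane CH and not of the ring CH2; this should be secured by the higher migratory aptitude of the secondary strained-ring carbon (the carbon type that migrates in Baeyer–Villiger oxidation of nopinone-type ketones), by inductive deactivation of the CH2 next to the silyloxy-bearing carbon, and by the zinc chelate, which holds the carbinol–cyclobutyl bond antiperiplanar to the epoxide C–O bond.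

**Step 13**
Reactants: 16 β-hydroxy ketone
Product: 17 3-(tert-butyldimethylsilyloxy)-6-(hydroxymethyl)-2,6-dimethyltricyclo[5.4.0.0^{2,8}]undec-9-en-5-ol (5-OH syn to C8)
Conditions: Me4NBH(OAc)3, MeCN/AcOH, −20 °C
Reagents that add atoms: none
Why: Evans–Saksena reduction: the acetoxyborohydride bound to the primary hydroxyl should deliver hydride to the ketone from the CH2OH face, placing 5-OH trans to CH2OH.

**Step 14**
Reactants: 17 diol
Product: 19 3-(tert-butyldimethylsilyloxy)-5-hydroxy-6-(hydroxymethyl)-2,6-dimethyltricyclo[5.4.0.0^{2,8}]undec-9-en-11-one, via allylic alcohol 18 (not isolated)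
Conditions: SeO2 (0.5 equiv), t-BuOOH, CH2Cl2, rt; then MnO2, CH2Cl2, rt
Reagents that add atoms: tert-butyl hydroperoxide, CC(C)(C)OO, oxygen relayed by selenium dioxide, O=[Se]=O
Why: Selenium dioxide allylic hydroxylation (ene reaction then [2,3]-shift, no transposition) at the only allylic CH2, the other allylic position being a bridgehead, followed by MnO2 oxidation that is selective for the allylic alcohol.

**Step 15**
Reactants: 19 enone diol
Product: 20 3-(tert-butyldimethylsilyloxy)-5-hydroxy-6-(hydroxymethyl)-2,6,9-trimethyltricyclo[5.4.0.0^{2,8}]undecan-11-one (9-CH3 syn to C7)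
Conditions: Me2CuLi (5 equiv, from MeLi and CuI), Et2O, −78 → −30 °C; NH4Cl/NH3 work-up
Reagents that add atoms: lithium dimethylcuprate, [Li+].C[Cu-]C (from methyllithium, [Li]C, and CuI)
Why: Gilman cuprate conjugate addition to the bicyclo[3.1.1]heptenone; the methyl should enter from the side of C7, anti to the C2 methyl that projects over the enone bridge, as in additions to apoverbenone.

**Step 16**
Reactants: 20 silyl ether
Product: 21 3,5-dihydroxy-6-(hydroxymethyl)-2,6,9-trimethyltricyclo[5.4.0.0^{2,8}]undecan-11-one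
Conditions: HF·pyridine, THF, rt → 40 °C
Reagents that add atoms: none
Why: Fluoride-mediated desilylation of the secondary silyl ether; no stereocentre is touched.

**Step 17**
Reactants: 21 triol
Product: 22 6-[(tert-butyldimethylsilyloxy)methyl]-3,5-dihydroxy-2,6,9-trimethyltricyclo[5.4.0.0^{2,8}]undecan-11-one
Conditions: TBSCl (1.1 equiv), imidazole, CH2Cl2, 0 °C
Reagents that add atoms: tert-butyldimethylsilyl chloride, CC(C)(C)[Si](C)(C)Cl
Why: Selective silylation of the primary hydroxyl in the presence of two secondary hydroxyls that each adjoin a quaternary carbon.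

**Step 18**
Reactants: 22 diol; 23 angelic acid
Product: 25 6-[(tert-butyldimethylsilyloxy)methyl]-2,6,9-trimethyl-11-oxotricyclo[5.4.0.0^{2,8}]undecane-3,5-diyl bis[(Z)-2-methylbut-2-enoate], via mixed anhydride 24 (not isolated)
Conditions: 2,4,6-trichlorobenzoyl chloride, Et3N, toluene, rt; then 22, 80 °C (no DMAP)
Reagents that add atoms: 2,4,6-trichlorobenzoyl chloride, O=C(Cl)c1c(Cl)cc(Cl)cc1Cl (atoms only in 24)
Why: Yamaguchi-type esterification through the angelic 2,4,6-trichlorobenzoic mixed anhydride without nucleophilic catalyst, the conditions that best preserve the Z geometry of angelates.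

**Step 19**
Reactants: 25 silyl ether bis-angelate
Product: 26 target, 3,5-bis[(Z)-2-methylbut-2-enoyloxy]-6-(hydroxymethyl)-2,6,9-trimethyltricyclo[5.4.0.0^{2,8}]undecan-11-one
Conditions: HF·pyridine, pyridine/THF, 0 °C → rt
Reagents that add atoms: none
Why: Buffered fluoride desilylation of the primary silyl ether, which should leave the base- and heat-sensitive angelates untouched.

**Compound list**

1 | (R)-Wieland–Miescher ketone, (8aR)-8a-methyl-3,4,8,8a-tetrahydronaphthalene-1,6(2H,7H)-dione | O=C1CC[C@]2(C)C(=C1)CCCC2=O | starting material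
2 | (4aR,5R)-5-hydroxy-4a-methyl-4,4a,5,6,7,8-hexahydronaphthalen-2(3H)-one (OH cis to angular CH3) | O=C1CC[C@]2(C)C(=C1)CCC[C@H]2O | intermediate
3 | (1R,8aR)-8a-methyl-6-oxo-1,2,3,4,6,7,8,8a-octahydronaphthalen-1-yl 4-methylbenzenesulfonate | O=C1CC[C@]2(C)C(=C1)CCC[C@H]2OS(=O)(=O)c1ccc(C)cc1 | intermediate
4 | linear dienol trimethylsilyl ether of 3 | C[Si](C)(C)OC1=CC2=CCC[C@@H](OS(=O)(=O)c3ccc(C)cc3)[C@]2(C)CC1 | intermediate (not isolated)
5 | 4-hydroxy-8a-methyl-6-oxo-1,2,3,4,6,7,8,8a-octahydronaphthalen-1-yl 4-methylbenzenesulfonate (1-OTs, 4-OH, 8a-CH3 cis) | O=C1CC[C@]2(C)C(=C1)[C@@H](O)CC[C@H]2OS(=O)(=O)c1ccc(C)cc1 | intermediate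
6 | cis-fused 4-hydroxy-8a-methyl-6-oxodecahydronaphthalen-1-yl 4-methylbenzenesulfonate (1-OTs, 4-OH, 4a-H, 8a-CH3 on one face) | O=C1CC[C@]2(C)[C@H](C1)[C@@H](O)CC[C@H]2OS(=O)(=O)c1ccc(C)cc1 | intermediate
7 | 3-hydroxy-1-methyltricyclo[4.4.0.0^{2,7}]decan-8-one (3-OH on the side of C1) | O=C1CC[C@]2(C)[C@@H]3[C@H]1[C@H]2CC[C@@H]3O | intermediate
8 | 1-methyltricyclo[4.4.0.0^{2,7}]dec-3-en-8-one | O=C1CC[C@]2(C)[C@@H]3[C@H]1[C@H]2CC=C3 | intermediate
9 | 1-methyltricyclo[4.4.0.0^{2,7}]deca-3,9-dien-8-one | O=C1C=C[C@]2(C)[C@@H]3[C@H]1[C@H]2CC=C3 | intermediate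
10 | 1-methyl-10-(pinacolboryl)tricyclo[4.4.0.0^{2,7}]dec-3-en-8-one (boron syn to C6) | O=C1C[C@@H](B2OC(C)(C)C(C)(C)O2)[C@]3(C)[C@@H]4[C@H]1[C@H]3CC=C4 | intermediate (not isolated)
11 | 10-hydroxy-1-methyltricyclo[4.4.0.0^{2,7}]dec-3-en-8-one (10-OH syn to C6) | O=C1C[C@@H](O)[C@]2(C)[C@@H]3[C@H]1[C@H]2CC=C3 | intermediate
12 | 10-(tert-butyldimethylsilyloxy)-1-methyltricyclo[4.4.0.0^{2,7}]dec-3-en-8-one | O=C1C[C@@H](O[Si](C)(C)C(C)(C)C)[C@]2(C)[C@@H]3[C@H]1[C@H]2CC=C3 | intermediate
13 | isopropenylmagnesium bromide | C=C(C)[Mg]Br | starting material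
14 | 10-(tert-butyldimethylsilyloxy)-1-methyl-8-(prop-1-en-2-yl)tricyclo[4.4.0.0^{2,7}]dec-3-en-8-ol (8-OH and 10-OSi syn to C6) | C=C(C)[C@]1(O)C[C@@H](O[Si](C)(C)C(C)(C)C)[C@]2(C)[C@@H]3[C@H]1[C@H]2CC=C3 | intermediate
15 | 10-(tert-butyldimethylsilyloxy)-1-methyl-8-[(R)-2-methyloxiran-2-yl]tricyclo[4.4.0.0^{2,7}]dec-3-en-8-ol | C[C@@]1(CO1)[C@]2(O)C[C@@H](O[Si](C)(C)C(C)(C)C)[C@]3(C)[C@@H]4[C@H]2[C@H]3CC=C4 | intermediate
16 | 3-(tert-butyldimethylsilyloxy)-6-(hydroxymethyl)-2,6-dimethyltricyclo[5.4.0.0^{2,8}]undec-9-en-5-one (3-OSi, 6-CH2OH syn to C1; 6-CH3 syn to C8) | O=C1C[C@@H](O[Si](C)(C)C(C)(C)C)[C@]2(C)[C@@H]3[C@@H]([C@H]2CC=C3)[C@@]1(C)CO | intermediate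
17 | 3-(tert-butyldimethylsilyloxy)-6-(hydroxymethyl)-2,6-dimethyltricyclo[5.4.0.0^{2,8}]undec-9-en-5-ol (5-OH syn to C8) | O[C@@H]1C[C@@H](O[Si](C)(C)C(C)(C)C)[C@]2(C)[C@@H]3[C@@H]([C@H]2CC=C3)[C@@]1(C)CO | intermediate
18 | 3-(tert-butyldimethylsilyloxy)-6-(hydroxymethyl)-2,6-dimethyltricyclo[5.4.0.0^{2,8}]undec-9-ene-5,11-diol (C11 epimers) | O[C@@H]1C[C@@H](O[Si](C)(C)C(C)(C)C)[C@]2(C)[C@@H]3[C@@H]([C@H]2C(O)C=C3)[C@@]1(C)CO | intermediate (not isolated)
19 | 3-(tert-butyldimethylsilyloxy)-5-hydroxy-6-(hydroxymethyl)-2,6-dimethyltricyclo[5.4.0.0^{2,8}]undec-9-en-11-one | O[C@@H]1C[C@@H](O[Si](C)(C)C(C)(C)C)[C@]2(C)[C@@H]3[C@@H]([C@H]2C(=O)C=C3)[C@@]1(C)CO | intermediate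
20 | 3-(tert-butyldimethylsilyloxy)-5-hydroxy-6-(hydroxymethyl)-2,6,9-trimethyltricyclo[5.4.0.0^{2,8}]undecan-11-one (9-CH3 syn to C7) | O[C@@H]1C[C@@H](O[Si](C)(C)C(C)(C)C)[C@]2(C)[C@@H]3[C@@H]([C@H]2C(=O)C[C@H]3C)[C@@]1(C)CO | intermediate
21 | 3,5-dihydroxy-6-(hydroxymethyl)-2,6,9-trimethyltricyclo[5.4.0.0^{2,8}]undecan-11-one | O[C@@H]1C[C@@H](O)[C@]2(C)[C@@H]3[C@@H]([C@H]2C(=O)C[C@H]3C)[C@@]1(C)CO | intermediate
22 | 6-[(tert-butyldimethylsilyloxy)methyl]-3,5-dihydroxy-2,6,9-trimethyltricyclo[5.4.0.0^{2,8}]undecan-11-one | O[C@@H]1C[C@@H](O)[C@]2(C)[C@@H]3[C@@H]([C@H]2C(=O)C[C@H]3C)[C@@]1(C)CO[Si](C)(C)C(C)(C)C | intermediate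
23 | angelic acid, (Z)-2-methylbut-2-enoic acid | C/C=C(/C)C(=O)O | starting material
24 | angelic 2,4,6-trichlorobenzoic anhydride | C/C=C(/C)C(=O)OC(=O)c1c(Cl)cc(Cl)cc1Cl | intermediate (not isolated)
25 | 6-[(tert-butyldimethylsilyloxy)methyl]-2,6,9-trimethyl-11-oxotricyclo[5.4.0.0^{2,8}]undecane-3,5-diyl bis[(Z)-2-methylbut-2-enoate] | C/C=C(/C)C(=O)O[C@@H]1C[C@@H](OC(=O)/C(C)=C\C)[C@]2(C)[C@@H]3[C@@H]([C@H]2C(=O)C[C@H]3C)[C@@]1(C)CO[Si](C)(C)C(C)(C)C | intermediate
26 | 3,5-bis[(Z)-2-methylbut-2-enoyloxy]-6-(hydroxymethyl)-2,6,9-trimethyltricyclo[5.4.0.0^{2,8}]undecan-11-one (3-O and 6-CH2OH syn to C1; 5-O and 6-CH3 syn to C8; 9-CH3 syn to C7) | C/C=C(/C)C(=O)O[C@@H]1C[C@@H](OC(=O)/C(C)=C\C)[C@]2(C)[C@@H]3[C@@H]([C@H]2C(=O)C[C@H]3C)[C@@]1(C)CO | target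

**Totals**

Total step count: 19. Longest linear sequence: 19 steps (from 1).

**Steps most likely to fail**

Step 12 (ring enlargement). The ring CH2 may shift in place of the cyclobutane CH, or bromide may open the activated epoxide before any shift occurs. The fallback sets out from 15 and returns at 21; it makes the competing carbon unable to migrate by raising C3 to a ketone. HF·pyridine removes the silyl group to give the epoxy diol F1. Dess–Martin periodinane oxidises its secondary hydroxyl to the epoxy β-hydroxy ketone F2. ZnBr2 then shifts the only migration-competent carbon and gives the ring-enlarged 1,3-diketone F3. Excess Me4NBH(OAc)3 reduces C5 (hydride from the CH2OH side) and then C3 (hydride from the new 5-OH side), each anti, to the triol F4. SeO2/t-BuOOH gives the allylic alcohol F5, MnO2 gives the enone F6, and Me2CuLi under the conditions of step 15 gives 21.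

Step 11 (directed epoxidation). Oxygen may be delivered to the other face of the isopropenyl group, since the A(1,2) argument is the least secure stereochemical prediction of the route; after the shift this would give the C6 epimer. The fallback sets out from 12 and returns at 16; it exchanges the roles of the two substituents at the future C6 so that the same facial preference serves. Ketone 12 and [2-(4-methoxybenzyloxymethyl)vinyl]magnesium bromide (LaCl3·2LiCl) give the carbinol F7. VO(acac)2/t-BuOOH gives the epoxide F8. ZnBr2 gives the rearranged hydroxy ketone F9, in which the epoxide-derived CH2OH stands where the methyl is needed and the CH2OPMB where CH2OH is needed. 1,1'-Thiocarbonyldiimidazole gives the imidazole-1-carbothioate F10. Bu3SnH/AIBN (Barton–McCombie, at high tin hydride concentration so that hydrogen transfer outruns a 1,2-acyl shift of the β-keto radical) gives the methyl compound F11. DDQ removes the PMB group to give 16.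

Step 18 (double angeloylation). The activated angelate may isomerise from Z to E, and acylation of two secondary alcohols next to quaternary carbons may stall. The fallback sets out from 22 and returns at 25; it forms the Z double bonds after the acylation. 2-[Bis(2,2,2-trifluoroethoxy)phosphoryl]propanoic acid, DIC and DMAP give the bis(phosphonopropionate) F12. KHMDS/18-crown-6 and acetaldehyde at −78 °C (Still–Gennari olefination) give 25.

**Further compounds**

F1 | step 12 | 1-methyl-8-[(R)-2-methyloxiran-2-yl]tricyclo[4.4.0.0^{2,7}]dec-3-ene-8,10-diol | C[C@@]1(CO1)[C@]2(O)C[C@@H](O)[C@]3(C)[C@@H]4[C@H]2[C@H]3CC=C4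
F2 | step 12 | 8-hydroxy-1-methyl-8-[(R)-2-methyloxiran-2-yl]tricyclo[4.4.0.0^{2,7}]dec-3-en-10-one | C[C@@]1(CO1)[C@]2(O)CC(=O)[C@]3(C)[C@@H]4[C@H]2[C@H]3CC=C4
F3 | step 12 | 6-(hydroxymethyl)-2,6-dimethyltricyclo[5.4.0.0^{2,8}]undec-9-ene-3,5-dione | O=C1CC(=O)[C@]2(C)[C@@H]3[C@@H]([C@H]2CC=C3)[C@@]1(C)CO
F4 | step 12 | 6-(hydroxymethyl)-2,6-dimethyltricyclo[5.4.0.0^{2,8}]undec-9-ene-3,5-diol | O[C@@H]1C[C@@H](O)[C@]2(C)[C@@H]3[C@@H]([C@H]2CC=C3)[C@@]1(C)CO
F5 | step 12 | 6-(hydroxymethyl)-2,6-dimethyltricyclo[5.4.0.0^{2,8}]undec-9-ene-3,5,11-triol (C11 epimers) | O[C@@H]1C[C@@H](O)[C@]2(C)[C@@H]3[C@@H]([C@H]2C(O)C=C3)[C@@]1(C)CO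
F6 | step 12 | 3,5-dihydroxy-6-(hydroxymethyl)-2,6-dimethyltricyclo[5.4.0.0^{2,8}]undec-9-en-11-one | O[C@@H]1C[C@@H](O)[C@]2(C)[C@@H]3[C@@H]([C@H]2C(=O)C=C3)[C@@]1(C)CO
F7 | step 11 | 10-(tert-butyldimethylsilyloxy)-8-[3-(4-methoxybenzyloxy)prop-1-en-2-yl]-1-methyltricyclo[4.4.0.0^{2,7}]dec-3-en-8-ol | COc1ccc(COCC(=C)[C@]2(O)C[C@@H](O[Si](C)(C)C(C)(C)C)[C@]3(C)[C@@H]4[C@H]2[C@H]3CC=C4)cc1
F8 | step 11 | 10-(tert-butyldimethylsilyloxy)-8-{2-[(4-methoxybenzyloxy)methyl]oxiran-2-yl}-1-methyltricyclo[4.4.0.0^{2,7}]dec-3-en-8-ol | COc1ccc(COC[C@]2(CO2)[C@]3(O)C[C@@H](O[Si](C)(C)C(C)(C)C)[C@]4(C)[C@@H]5[C@H]3[C@H]4CC=C5)cc1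
F9 | step 11 | 3-(tert-butyldimethylsilyloxy)-6-(hydroxymethyl)-6-[(4-methoxybenzyloxy)methyl]-2-methyltricyclo[5.4.0.0^{2,8}]undec-9-en-5-one (CH2OH syn to C8, CH2OPMB syn to C1) | O=C1C[C@@H](O[Si](C)(C)C(C)(C)C)[C@]2(C)[C@@H]3[C@@H]([C@H]2CC=C3)[C@@]1(CO)COCc1ccc(OC)cc1
F10 | step 11 | O-alkyl 1H-imidazole-1-carbothioate of F9 | O=C1C[C@@H](O[Si](C)(C)C(C)(C)C)[C@]2(C)[C@@H]3[C@@H]([C@H]2CC=C3)[C@@]1(COC(=S)n1ccnc1)COCc1ccc(OC)cc1
F11 | step 11 | 3-(tert-butyldimethylsilyloxy)-6-[(4-methoxybenzyloxy)methyl]-2,6-dimethyltricyclo[5.4.0.0^{2,8}]undec-9-en-5-one | O=C1C[C@@H](O[Si](C)(C)C(C)(C)C)[C@]2(C)[C@@H]3[C@@H]([C@H]2CC=C3)[C@@]1(C)COCc1ccc(OC)cc1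
F12 | step 18 | 3,5-bis{2-[bis(2,2,2-trifluoroethoxy)phosphoryl]propanoate} of 22 | CC(P(=O)(OCC(F)(F)F)OCC(F)(F)F)C(=O)O[C@@H]1C[C@@H](OC(=O)C(C)P(=O)(OCC(F)(F)F)OCC(F)(F)F)[C@]2(C)[C@@H]3[C@@H]([C@H]2C(=O)C[C@H]3C)[C@@]1(C)CO[Si](C)(C)C(C)(C)C
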